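The ratio I wanted was what is lost per hour over the links present, which I call the link loss constant λ (a pseudo-first-order constant). I counted as lost whatever is neither links nor first end groups, all as fractions of the first end groups charged.

| flask | first end groups | second end groups | remark | time |
|---|---|---|---|---|
| noon | 20 mM | 19 mM | run made earlier |  |
| autumn | 20 mM | 27 mM | run made earlier |  |
| dawn | 20 mM | 42 mM | run made earlier |  |
| midnight | 30 mM | 19 mM | run made earlier |  |
| Sunday's | 20 mM | 19.0 mM | a single well-mixed tank run continuously and read at steady state, 5.0 h in it on average |  |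
| Saturday's | 20 mM | 19.0 mM (fed, over 4.00 h) | a stirred flask in which second end groups is dosed at a steady rate over 4.00 h without added volume, worked up at 5.0 h | 5.0 h |
| Friday's | 20 mM | 19.0 mM | a closed flask charged with all of it at once and left for 5.0 h | 5.0 h |
| Monday's | 20 mM | 19.0 mM | plug flow through a tube for 5.0 h, no back-mixing | 5.0 h |

| run | time / h | links / % | first end groups / % |
|---|---|---|---|
| noon | 0.667 | 54.1 | 39.1 |
| noon | 1.33 | 50.0 | 36.9 |
| noon | 2.00 | 45.6 | 34.8 |
| noon | 2.50 | 42.9 | 34.1 |
| noon | 3.00 | 40.2 | 33.0 |
| autumn | 0.667 | 63.8 | 29.2 |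
| autumn | 1.33 | 59.2 | 27.1 |
| autumn | 2.00 | 53.7 | 25.2 |
| autumn | 2.50 | 51.3 | 24.3 |
| autumn | 3.00 | 47.5 | 23.4 |
| dawn | 0.667 | 73.8 | 19.1 |
| dawn | 1.33 | 67.4 | 17.8 |
| dawn | 2.00 | 62.8 | 16.8 |
| dawn | 2.50 | 58.1 | 15.7 |
| dawn | 3.00 | 55.0 | 14.9 |
| midnight | 0.667 | 42.0 | 51.3 |
| midnight | 1.33 | 37.7 | 48.5 |
| midnight | 2.00 | 33.5 | 46.2 |
| midnight | 2.50 | 31.2 | 44.6 |
| midnight | 3.00 | 28.6 | 43.1 |

(readings scatter by 0.3 percentage points)

1. the set-up with the highest amount of links at the outlet or at the end, in percent of the first end groups put in ("none" if the first two lie within 2 percentage points) (Sunday's / Saturday's / Friday's / Monday's / none)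
2. amount of links at the outlet or at the end, in percent of the first end groups put in, Sunday's
3. amount of links at the outlet or at the end, in percent of the first end groups put in, Saturday's
4. amount of links at the outlet or at the end, in percent of the first end groups put in, Friday's
5. amount of links at the outlet or at the end, in percent of the first end groups put in, Monday's

- the stated concentrations are those of everything mixed, before any reaction; amounts are the same in each set-up
- the feed brings no volume worth counting
- the earlier runs were made in a closed, stirred flask

Noon gave 0.182 h⁻¹ at a mean fraction f of first end groups of 36.1%; dawn gave 0.153 h⁻¹ at 17.0%. So, at this charge of first end groups, I read a straight line: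

λ = 0.127 h⁻¹ + 0.151 h⁻¹ · f

The autumn run, left out of the line, reads 0.170 h⁻¹ against 0.167 h⁻¹ from the line. At the last noon reading, f = 33.0%, the line gives λ = 0.177 h⁻¹, and I carried both values on for the late part of a flask.

My chain then ran as follows. Noon shares its charge with Friday's and Monday's, and the fall in links made up 0.695 of its loss, so:

Friday's, Monday's: 40.2% · exp(−0.695 · 0.177 h⁻¹ · 2.00 h) = 31.4%

Sunday's: (1 − f) / (1 + λ · 5.0 h) = 35.5%

For Saturday's, loss is λ times link-hours. I took f as 0.5 on average, so λ = 0.203 h⁻¹. A straight rise to 40.2% over the feed gave 1.21 h and 42.4%. That was the weak link: noon already held 54.1% links at 0.667 h, so I let the rise bend. Weighting the feed by 0.667 gave 1.47 h and 37.1%. My figures for Saturday's and Sunday's stood 1.6 percentage points apart, inside the 2 points margin.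

The forecast stood at 36%, 37%, 31% and 31%, best none, reasoning that “links stay low early, so less is lost”.

The flasks gave 34.8% for Sunday's, 38.0% for Saturday's, and 31.6% for Friday's and Monday's, so the best was Saturday's, ahead by 3.2 points.

    links → over-reaction product (k = 3.40 × 10⁻⁵ s⁻¹)
    first end groups + links → side product (k = 0.00130 M⁻¹ s⁻¹)
    first end groups + second end groups ⇌ links + released group (K = 2.40, k = 0.0810 M⁻¹ s⁻¹)

Saturday's ended with 17.9% over-reaction product against 25.9% in Monday's. In Saturday's last hour, 0.177 h⁻¹ times the mean links gives 7.07%, and links and first end groups together fell by 7.36%. The neighbour of Saturday's charged with 48 mM of second end groups ended with f = 11.0%, where the line puts λ at 0.144 h⁻¹, lower than 0.177 h⁻¹, and it held 49.3% links.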